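The route cuts two neighbouring bonds of the benzene ring at once, C1–C7 and C2–Br (C1 carries the chain C7–C8, C2 and C3 bromine, C4 and C5 oxygen, C6 hydrogen). Both are made by 1,2-difunctionalisation of a C1–C2 aryne: a vinyl Grignard reagent adds at C1 and the C2 arylmagnesium so formed is brominated in the same flask. The step exploits the contiguous C1(chain)–C2(Br)–C3(Br) array, the C3 bromine steering the nucleophile to C1. The aryne precursor is a 2-iodoaryl 4-chlorobenzenesulfonate (oxygen on C1, iodine on C2) that already holds the C3 bromine and the C4/C5 methyl ethers.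

Key step: step 4

Remark: the target is taken as the free hydrogen sulfate exactly as drawn and has no stereocentre; 3-bromo-4,5-dimethoxybenzaldehyde (the methyl ether of 5-bromovanillin) is taken as a purchasable starting material, which saves an O-methylation.

Step 1
Reactants: 1 3-bromo-4,5-dimethoxybenzaldehyde
Product: 3 3-bromo-4,5-dimethoxyphenol, via 3-bromo-4,5-dimethoxyphenyl formate 2 (not isolated)
Conditions: mCPBA, CH2Cl2, 0 °C → rt; then K2CO3 (catalytic), MeOH, rt
Reagents that add atoms: meta-chloroperoxybenzoic acid, O=C(OO)c1cccc(Cl)c1
Why: Baeyer–Villiger oxidation of an electron-rich benzaldehyde, in which the aryl group activated by the para methoxy group migrates in preference to hydride to give formate 2, followed by base-catalysed methanolysis (a Dakin-type overall change) that should leave the aryl bromide and the methyl ethers untouched.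

Step 2
Reactants: 3 3-bromo-4,5-dimethoxyphenol
Product: 4 3-bromo-2-iodo-4,5-dimethoxyphenol
Conditions: NIS (1 equiv), p-toluenesulfonic acid monohydrate (catalytic), MeCN, −20 → 0 °C, dark
Reagents that add atoms: N-iodosuccinimide, O=C1CCC(=O)N1I
Why: Electrophilic aromatic iodination, in which both free positions are ortho to the hydroxyl but only C2 is also para to the in-plane C5 methoxy group, the same preference that places a second halogen next to the first in 5-halovanillin-type rings, while one equivalent of reagent at low temperature should limit twofold iodination.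

Step 3
Reactants: 4 3-bromo-2-iodo-4,5-dimethoxyphenol, 5 4-chlorobenzenesulfonyl chloride
Product: 6 3-bromo-2-iodo-4,5-dimethoxyphenyl 4-chlorobenzenesulfonate
Conditions: Et3N, 4-(dimethylamino)pyridine (catalytic), CH2Cl2, 0 °C → rt
Reagents that add atoms: 4-chlorobenzenesulfonyl chloride 5, O=S(=O)(Cl)c1ccc(Cl)cc1
Why: O-Sulfonylation of a phenol (nucleophilic substitution at sulfur under acyl-transfer catalysis) is routine even beside an ortho iodine and installs a leaving group that should depart only once C2 is metalated.

Step 4
Reactants: 6 3-bromo-2-iodo-4,5-dimethoxyphenyl 4-chlorobenzenesulfonate, 7 vinylmagnesium bromide, 8 1,2-dibromotetrachloroethane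
Product: 12 2,3-dibromo-4,5-dimethoxystyrene, via magnesiated aryl sulfonate 9 (not isolated), via 3-bromo-4,5-dimethoxybenzyne 10 (not isolated), via 2-bromo-6-vinylarylmagnesium bromide 11 (not isolated)
Conditions: iPrMgCl (1.05 equiv), THF, −78 °C, 30 min; CH2=CHMgBr (3 equiv), −78 → −40 °C; then BrCl2C–CCl2Br (4 equiv), −78 → 0 °C
Reagents that add atoms: vinylmagnesium bromide 7, C=C[Mg]Br; 1,2-dibromotetrachloroethane 8, BrC(Cl)(Cl)C(Cl)(Cl)Br; isopropylmagnesium chloride, CC(C)[Mg]Cl (magnesium and chlorine carried in 9 only)
Why: Exchange of the C2 iodine for magnesium at −78 °C gives 9, which on warming expels chloromagnesium 4-chlorobenzenesulfonate from C1 to give aryne 10; vinylmagnesium bromide adds to C1 and the resulting C2 Grignard 11 attacks a bromine of 8, releasing tetrachloroethylene and forming the C1–C7 and C2–Br bonds in one flask. The closest known reaction type is the three-component coupling of an aryne released from a 2-iodoaryl sulfonate by iPrMgCl, that is, carbomagnesiation of the aryne followed by electrophilic quench of the ortho arylmagnesium. No ring is closed and no stereocentre is created. The step needs iodine-over-bromine selectivity in the exchange, which the weaker carbon–iodine bond flanked by two electron-withdrawing neighbours should secure with one equivalent of iPrMgCl at −78 °C, and loss of the sulfonate in preference to the C3 bromide from 9, which the much better leaving group on C1 should secure. It needs addition at C1 and not at C2: the inductively withdrawing C3 bromine distorts the aryne so that C1 is the more electrophilic, unhindered terminus and the developing negative charge on C2 lies next to bromine. It finally needs 11 to survive, so the mixture is not warmed beyond about −40 °C and is re-cooled before 8 is added, and an excess of the vinyl Grignard reagent, introduced only after the exchange is complete, should keep isopropyl and aryl Grignard species from capturing the aryne.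

Step 5
Reactants: 12 2,3-dibromo-4,5-dimethoxystyrene
Product: 14 2-(2,3-dibromo-4,5-dimethoxyphenyl)ethanol, via B-alkyl-9-BBN adduct 13 (not isolated)
Conditions: 9-BBN (1.5 equiv), THF, 0 °C → rt; then NaOH aq, H2O2, 0 °C → rt
Reagents that add atoms: 9-borabicyclo[3.3.1]nonane, B1C2CCCC1CCC2 (boron framework carried in 13 only); hydrogen peroxide, OO
Why: Anti-Markovnikov hydroboration of a styrene with the bulky dialkylborane 9-BBN places boron on the terminal carbon C8, and alkaline peroxide oxidation turns the carbon–boron bond into the primary alcohol, while aryl bromides and methyl ethers are inert to both reagents.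

Step 6
Reactants: 14 2-(2,3-dibromo-4,5-dimethoxyphenyl)ethanol
Product: 15 3,4-dibromo-5-(2-hydroxyethyl)benzene-1,2-diol
Conditions: BBr3 (4 equiv), CH2Cl2, −78 → 0 °C; then H2O, 0 °C, argon
Reagents that add atoms: none
Why: Lewis-acid cleavage of aryl methyl ethers (BBr3 demethylation) proceeds by bromide attack on the boron-activated methyl groups, and keeping the mixture at or below 0 °C with a cold quench should leave the primary alcohol as a hydrolysable borate instead of exchanging it for bromide.

Step 7
Reactants: 15 3,4-dibromo-5-(2-hydroxyethyl)benzene-1,2-diol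
Product: 17 2-(2,3-dibromo-4,5-dihydroxyphenyl)ethyl hydrogen sulfate, via triethylammonium alkyl sulfate 16 (not isolated)
Conditions: SO3·NEt3 (1.2 equiv), DMF, rt, argon; then strongly acidic cation-exchange resin (H+ form), H2O, 0 °C; freeze-drying
Reagents that add atoms: sulfur trioxide–triethylamine complex, CC[N+](CC)(CC)S(=O)(=O)[O-]
Why: O-Sulfation with an amine–sulfur trioxide complex, in which, with no base added, the neutral primary alcohol is a better nucleophile than the two electron-poor catechol hydroxyls (one of them shielded by the C3 bromine), so a single sulfate ester should form on the C8 oxygen and proton exchange on the resin should give the free hydrogen sulfate.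

Compound list
1 | 3-bromo-4,5-dimethoxybenzaldehyde | COc1cc(C=O)cc(Br)c1OC | starting material
2 | 3-bromo-4,5-dimethoxyphenyl formate | COc1cc(OC=O)cc(Br)c1OC | intermediate
3 | 3-bromo-4,5-dimethoxyphenol | COc1cc(O)cc(Br)c1OC | intermediate
4 | 3-bromo-2-iodo-4,5-dimethoxyphenol | COc1cc(O)c(I)c(Br)c1OC | intermediate
5 | 4-chlorobenzenesulfonyl chloride | O=S(=O)(Cl)c1ccc(Cl)cc1 | starting material
6 | 3-bromo-2-iodo-4,5-dimethoxyphenyl 4-chlorobenzenesulfonate | COc1cc(OS(=O)(=O)c2ccc(Cl)cc2)c(I)c(Br)c1OC | intermediate
7 | vinylmagnesium bromide | C=C[Mg]Br | starting material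
8 | 1,2-dibromotetrachloroethane | BrC(Cl)(Cl)C(Cl)(Cl)Br | starting material
9 | [2-bromo-6-(4-chlorophenylsulfonyloxy)-3,4-dimethoxyphenyl]magnesium chloride | COc1cc(OS(=O)(=O)c2ccc(Cl)cc2)c([Mg]Cl)c(Br)c1OC | intermediate
10 | 3-bromo-4,5-dimethoxybenzyne | COC1=CC#CC(Br)=C1OC | intermediate
11 | (2-bromo-3,4-dimethoxy-6-vinylphenyl)magnesium bromide | C=Cc1cc(OC)c(OC)c(Br)c1[Mg]Br | intermediate
12 | 2,3-dibromo-4,5-dimethoxystyrene | C=Cc1cc(OC)c(OC)c(Br)c1Br | intermediate
13 | 9-[2-(2,3-dibromo-4,5-dimethoxyphenyl)ethyl]-9-borabicyclo[3.3.1]nonane | COc1cc(CCB2C3CCCC2CCC3)c(Br)c(Br)c1OC | intermediate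
14 | 2-(2,3-dibromo-4,5-dimethoxyphenyl)ethanol | COc1cc(CCO)c(Br)c(Br)c1OC | intermediate
15 | 3,4-dibromo-5-(2-hydroxyethyl)benzene-1,2-diol | OCCc1cc(O)c(O)c(Br)c1Br | intermediate
16 | triethylammonium 2-(2,3-dibromo-4,5-dihydroxyphenyl)ethyl sulfate | CC[NH+](CC)CC.[O-]S(=O)(=O)OCCc1cc(O)c(O)c(Br)c1Br | intermediate
17 | 2-(2,3-dibromo-4,5-dihydroxyphenyl)ethyl hydrogen sulfate | O=S(=O)(O)OCCc1cc(O)c(O)c(Br)c1Br | target

Total step count: 7
Longest linear sequence: 7 steps (1 → 17)

Steps most likely to fail

Step 4. The magnesiated intermediates may lose the C3 bromide instead of, or after, the sulfonate, which would open the wrong aryne or a second aryne and lead to double vinylation. Isopropyl or aryl Grignard species may also capture the aryne, and the vinyl addition may be poorly regioselective. The fallback abandons the aryne and sets out from aldehyde 1. Electrophilic bromination para to the C5 methoxy group (Br2, AcOH, rt → 50 °C) should give 2,3-dibromo-4,5-dimethoxybenzaldehyde F1. Wittig methylenation (Ph3PCH3Br, KOtBu, THF, 0 °C) then turns the aldehyde carbon into C7 and returns to the route at styrene 12.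

Step 7. A phenolic hydroxyl may be sulfated in competition with the alcohol, more than one sulfate may be introduced, or the ester may be lost during proton exchange. The fallback sets out from triol 15. The two phenols are acetylated selectively under degassed aqueous alkaline conditions (Ac2O, NaOH aq, 0 °C, argon), where phenoxides react and the alcohol does not, to give 3,4-dibromo-5-(2-hydroxyethyl)-1,2-phenylene diacetate F2. Sulfation (SO3·NEt3, DMF, rt) then has only the alcohol to attack and gives triethylammonium 2-(4,5-diacetoxy-2,3-dibromophenyl)ethyl sulfate F3. Ammonia in methanol removes both acetates, and proton exchange on the resin returns to the route at 17.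

Step 2. Iodination may take place at the other ortho position C6, or at both ortho positions. The fallback sets out from phenol 3 and fixes the site by acidity, not by electrophilic preference. The hydroxyl is protected as its methoxymethyl ether (MOMCl, iPr2NEt, CH2Cl2) to give 1-bromo-2,3-dimethoxy-5-(methoxymethoxy)benzene F4. LiN(iPr)2 in THF at −78 °C should remove only the proton between bromine and the acetal oxygen (C2), and quenching with I2 gives 3-bromo-2-iodo-4,5-dimethoxy-1-(methoxymethoxy)benzene F5. HCl in MeOH removes the acetal and returns to the route at iodophenol 4.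

Further compounds
F1 | step 4 | 2,3-dibromo-4,5-dimethoxybenzaldehyde | COc1cc(C=O)c(Br)c(Br)c1OC
F2 | step 7 | 3,4-dibromo-5-(2-hydroxyethyl)-1,2-phenylene diacetate | CC(=O)Oc1cc(CCO)c(Br)c(Br)c1OC(C)=O
F3 | step 7 | triethylammonium 2-(4,5-diacetoxy-2,3-dibromophenyl)ethyl sulfate | CC[NH+](CC)CC.CC(=O)Oc1cc(CCOS(=O)(=O)[O-])c(Br)c(Br)c1OC(C)=O
F4 | step 2 | 1-bromo-2,3-dimethoxy-5-(methoxymethoxy)benzene | COCOc1cc(Br)c(OC)c(OC)c1
F5 | step 2 | 3-bromo-2-iodo-4,5-dimethoxy-1-(methoxymethoxy)benzene | COCOc1cc(OC)c(OC)c(Br)c1I
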